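The data were generated by integration for substances that don't exist, and the scatter is random.

The ratio I looked for was the working share of the catalyst at the asked conversion: with substrates and partner held by that conversion, the rate goes as catalyst charged times that share.

in all of them: left-handed substrate 20 mM; right-handed substrate 20 mM; catalyst 0.20 mM
- beta: partner 45 mM; protic impurity 1 mM; run made earlier
- flask: partner 30.0 mM; protic impurity 1.00 mM

- beta (time / min: left-handed product / %): 0.200: 6.4; 0.667: 16.9; 1.00: 22.0; 1.50: 27.4; 2.50: 34.8; 3.00: 35.4

(scatter of a reading: 0.5 percentage points)

- catalyst is single-handed; left-handed substrate and right-handed substrate are mirror images of each other, charged as a racemate, each of them at the stated concentration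
- the earlier runs were read with a standard deviation of 0.5 percentage points
- no earlier run changes the charge of catalyst; that part of a forecast is a guess

- factor on the rate of making left-handed product when 30% of the left-handed substrate and right-handed substrate together are converted if catalyst is charged twice over
- factor on the rate when 30% of the left-handed substrate and right-handed substrate together are converted if catalyst is charged at 2.0 mM instead

In the beta run I took the first-order constant in remaining left-handed substrate: 0.685 min⁻¹ over the first reading, 0.291 min⁻¹ from 1.50 min to 3.00 min. I divided each by the mean partner over its span, counting left-handed product and protic impurity as partner used: 42.7 mM, then 31.4 mM. Late over early gives 0.578, the surviving share s of working catalyst, a reading for the middle of the later span. In beta the left-handed product read 27.4% at 1.50 min, near 30%; I expected the flask, with 30.0 mM of partner against 45 mM, to take longer by that ratio, about 2.25 min, which lies inside that span, so I carried s over to the flask.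

If the decline keeps its own clock and n times the catalyst shortens the time n-fold, the share becomes the n-th root of s, so the factor is n times that root over s. I reckoned 2.63 for doubling and 16.4 for 2.0 mM. One number was barely enough: s rests on few readings, and no run changes the catalyst.

The forecast gave 2 (1.4 to 3) and 10 (3.5 to 22), saying “I assume first order at fixed composition”; my factors stood higher.

The flask gave 2.50 and 15.1.

    partner + catalyst + left-handed substrate → catalyst + left-handed product (k = 1400 L² mol⁻² s⁻¹)
    catalyst ⇌ dormant form (K = 1.40, k = 0.00400 s⁻¹)
    partner + catalyst + right-handed substrate → catalyst + right-handed product (k = 220 L² mol⁻² s⁻¹)
    partner + protic impurity → quenched reagent (k = 11.0 L mol⁻¹ s⁻¹)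

The flask's factor for 2.0 mM stands above first order, and a part of this comes from the catalyst's slide into the dormant form, an off-cycle state: taking that step away lowers the apparent order in catalyst at the asked conversion from 1.4 to 1.0. At the asked conversion the dormant form held 36.3% of the flask's catalyst. For the flask charged at 2.0 mM, s gave a dormant share of 5.34%, and at the same conversion that flask holds 4.36%.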